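**Retrosynthetic overview**

1. The target 17 is taken back through ketal hydrolysis, O-acetylation and ester saponification to the cis-tetralol 13, and from there to the 2-tetralone 12 by a dynamic kinetic transfer hydrogenation (C1 is labile next to the C2 ketone).
2. Key disconnection: both benzylic aryl–carbon bonds of 12 (C8a–C1 and C4a–C4) are cut at once. This gives the ortho-chloro arylboronate 10 (nucleophilic at C4a, electrophilic at C8a) and the citronellal-derived enone 5, joined in one flask by rhodium-catalysed enantioselective 1,4-addition followed by palladium-catalysed ketone α-arylation.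
3. Enabling feature: in ring B the oxygenated carbon C2 lies between C1 and C3, and C1 and C4 are bonded to the adjacent carbons C8a and C4a of the benzene ring A. With C2 at the ketone level, C4 becomes an enone β-carbon (electrophile) and C1 an enolizable α′-carbon (nucleophile), which a 1,2-ambiphilic arene can bridge.
4. Stereocentres: C11 comes from (S)-citronellal, C4 from the chiral diene on rhodium, and C1 and C2 together from the dynamic reduction, which funnels both C1 epimers of 12 into one alcohol.
5. Ring order: ring A is bought (6); a temporary dioxole ring is put on the catechol (step 5); ring B is closed in step 7; the dioxole is opened last.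

Key step: step 7

Remark: locants C1–C8a and C11 in the text are the tetralin-core locants of the target (C1 carries the side chain, C2 the acetoxy group, C4 the methyl group, C5 and C6 the catechol oxygens, C7 the carboxyl group, C11 is the side-chain stereocentre). In the systematic names (naphthalene-2-carboxylic acid numbering) core C4, C2 and C1 are C-5, C-7 and C-8.

Assumption: (S)-citronellal, (E)-1-bromoprop-1-ene and methyl 2,3,4-trihydroxybenzoate are taken as commercial materials.

**Route**

Step 1
Reactants: 1 (S)-citronellal; 2 (E)-1-bromoprop-1-ene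
Product: 4 (2E,6S)-6,10-dimethylundeca-2,9-dien-4-ol (both carbinol epimers), via (E)-prop-1-en-1-yllithium 3 (not isolated)
Conditions: 2, t-BuLi (2.0 equiv), Et2O, −78 °C; then 1, −78 → 0 °C; H2O quench
Reagents that add atoms: none
Why: bromine–lithium exchange proceeds with retention of the E geometry and the alkenyllithium adds 1,2 to the aldehyde; the new carbinol centre is uncontrolled and is erased in step 2, while the β-stereocentre of citronellal (C11) is not enolizable.

Step 2
Reactants: 4 (2E,6S)-6,10-dimethylundeca-2,9-dien-4-ol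
Product: 5 (2E,6S)-6,10-dimethylundeca-2,9-dien-4-one
Conditions: Dess–Martin periodinane (1.2 equiv), CH2Cl2, 0 °C → rt
Reagents that add atoms: none
Why: Dess–Martin oxidation of a secondary allylic alcohol under near-neutral conditions should keep the E alkene and the C11 stereocentre intact.

Step 3
Reactants: 6 methyl 2,3,4-trihydroxybenzoate
Product: 7 methyl 5-chloro-2,3,4-trihydroxybenzoate
Conditions: N-chlorosuccinimide (1.0 equiv), MeCN, 0 °C → rt, under N2
Reagents that add atoms: N-chlorosuccinimide, O=C1CCC(=O)N1Cl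
Why: electrophilic aromatic chlorination should go to C-5, which is ortho to the 4-OH, para to the 2-OH and meta to the ester, whereas C-6 is ortho to the ester.

Step 4
Reactants: 7 methyl 5-chloro-2,3,4-trihydroxybenzoate
Product: 8 methyl 5-chloro-2,3-dihydroxy-4-(trifluoromethanesulfonyloxy)benzoate
Conditions: PhNTf2 (1.0 equiv), Et3N (1.1 equiv), CH2Cl2, −20 → 0 °C
Reagents that add atoms: N-phenyl-bis(trifluoromethanesulfonimide), O=S(=O)(N(c1ccccc1)S(=O)(=O)C(F)(F)F)C(F)(F)F
Why: site-selective phenol sulfonylation: the 4-OH (para to the ester, ortho to chlorine) is the most acidic and is not hydrogen-bonded to the ester carbonyl, so one equivalent of base and a mild triflyl donor should mark this oxygen only.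

Step 5
Reactants: 8 methyl 5-chloro-2,3-dihydroxy-4-(trifluoromethanesulfonyloxy)benzoate
Product: 9 methyl 5-chloro-2,3-[(diphenylmethylene)dioxy]-4-(trifluoromethanesulfonyloxy)benzoate
Conditions: Ph2CCl2 (1.5 equiv), Ph2O, 170 °C, N2 sweep
Reagents that add atoms: dichlorodiphenylmethane, ClC(Cl)(c1ccccc1)c1ccccc1
Why: thermal ketalization of the only remaining catechol pair gives the diphenylmethylene ketal without base (no triflyl migration) and ties back the oxygen that will flank the carbon–boron bond.

Step 6
Reactants: 9 methyl 5-chloro-2,3-[(diphenylmethylene)dioxy]-4-(trifluoromethanesulfonyloxy)benzoate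
Product: 10 methyl 5-chloro-2,3-[(diphenylmethylene)dioxy]-4-(4,4,5,5-tetramethyl-1,3,2-dioxaborolan-2-yl)benzoate
Conditions: B2pin2 (1.3 equiv), Pd(dppf)Cl2 (5 mol %), KOAc (3 equiv), 1,4-dioxane, 90 °C
Reagents that add atoms: bis(pinacolato)diboron, CC1(C)OB(OC1(C)C)B1OC(C)(C)C(C)(C)O1
Why: Miyaura borylation; zerovalent palladium with dppf inserts into the C–OTf bond much faster than into the C–Cl bond, so the chloride is kept for step 7.

Step 7
Reactants: 10 methyl 5-chloro-2,3-[(diphenylmethylene)dioxy]-4-(4,4,5,5-tetramethyl-1,3,2-dioxaborolan-2-yl)benzoate; 5 (2E,6S)-6,10-dimethylundeca-2,9-dien-4-one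
Product: 12 methyl (5R)-3,4-[(diphenylmethylene)dioxy]-5-methyl-8-[(2S)-6-methylhept-5-en-2-yl]-7-oxo-5,6,7,8-tetrahydronaphthalene-2-carboxylate (both C-8 epimers), via β-aryl ketone 11 (not isolated)
Conditions: [RhCl(C2H4)2]2 (2.5 mol %), (S,S)-Ph-bod* (5.5 mol %), K3PO4 (3 equiv), degassed 1,4-dioxane–H2O (10:1), 50 °C; then Pd(OAc)2 (5 mol %), XPhos (10 mol %), same flask, 100 °C
Reagents that add atoms: none
Why: Proposed new method: the aryl group passes from boron to monovalent rhodium, inserts enantioselectively 1,4 into enone 5 at C4 and is released by protonolysis as ketone 11; on heating, zerovalent palladium inserts into the C8a–Cl bond, the potassium enolate at C1 binds and C–C reductive elimination forms the C8a–C1 bond. The closest known reactions are the Hayashi–Miyaura addition to (E)-alkyl enones, the Buchwald–Hartwig-type intramolecular α-arylation of ketones, and one-flask rhodium/palladium relays of ortho-chloroarylboron reagents that close C–N or C–O bonds; the relay to a 2-tetralone and the doubly ortho-substituted aryl group are the untested parts. Ring B is closed at C1 by a 6-(enolendo) C-arylation through a seven-membered aryl(enolate)palladacycle, since closure through the C3 enolate would give a four-membered ring. C4 is set by the chiral diene, which by the model for (E)-alkyl enones should deliver the aryl group to the Re face of C4 (R; the sense is to be confirmed on (E)-pent-3-en-2-one); C1 forms as a labile epimer mixture that step 8 corrects, and C11 is untouched. The step needs rhodium to react only at C–B and palladium only at C–Cl (temperature staging, with the boronate consumed before palladium is added), 1,4- over 1,2-addition, and C- over O-arylation; the aryl-rhodium has no ortho hydrogen, so no 1,4-rhodium shift can compete.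

Step 8
Reactants: 12 methyl (5R)-3,4-[(diphenylmethylene)dioxy]-5-methyl-8-[(2S)-6-methylhept-5-en-2-yl]-7-oxo-5,6,7,8-tetrahydronaphthalene-2-carboxylate
Product: 13 methyl (5R,7R,8S)-3,4-[(diphenylmethylene)dioxy]-7-hydroxy-5-methyl-8-[(2S)-6-methylhept-5-en-2-yl]-5,6,7,8-tetrahydronaphthalene-2-carboxylate
Conditions: RuCl(p-cymene)(TsDPEN) (2 mol %; ligand enantiomer chosen to give 13), HCO2H–Et3N (5:2), degassed DMF, 40 °C
Reagents that add atoms: none
Why: Noyori–Ikariya transfer hydrogenation with dynamic kinetic resolution: C1 (benzylic and α to the ketone) epimerizes through the enol under Et3N while the catalyst delivers hydride to the Si face of C2, anti to the side chain of the matching C1 epimer, so both epimers should funnel into the 1,2-cis alcohol (C1 S, C2 R); the catalyst enantiomer is chosen by the CH/π model with the benzo-fused C1 flank in the aryl position, to be confirmed on 1-methyl-2-tetralone.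

Step 9
Reactants: 13 methyl (5R,7R,8S)-3,4-[(diphenylmethylene)dioxy]-7-hydroxy-5-methyl-8-[(2S)-6-methylhept-5-en-2-yl]-5,6,7,8-tetrahydronaphthalene-2-carboxylate
Product: 14 (5R,7R,8S)-3,4-[(diphenylmethylene)dioxy]-7-hydroxy-5-methyl-8-[(2S)-6-methylhept-5-en-2-yl]-5,6,7,8-tetrahydronaphthalene-2-carboxylic acid
Conditions: LiOH·H2O (5 equiv), THF–MeOH–H2O (3:1:1), 45 °C; then 1 M HCl to pH 3, 0 °C
Reagents that add atoms: lithium hydroxide, [Li+].[OH-]
Why: saponification of the methyl ester is done before the acetate exists; the ketal, the alkene and all stereocentres are inert to aqueous base.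

Step 10
Reactants: 14 (5R,7R,8S)-3,4-[(diphenylmethylene)dioxy]-7-hydroxy-5-methyl-8-[(2S)-6-methylhept-5-en-2-yl]-5,6,7,8-tetrahydronaphthalene-2-carboxylic acid
Product: 16 (5R,7R,8S)-7-acetoxy-3,4-[(diphenylmethylene)dioxy]-5-methyl-8-[(2S)-6-methylhept-5-en-2-yl]-5,6,7,8-tetrahydronaphthalene-2-carboxylic acid, via mixed carboxylic–acetic anhydride 15 (not isolated)
Conditions: Ac2O (3 equiv), pyridine, DMAP (10 mol %), CH2Cl2, rt; then H2O–THF, rt
Reagents that add atoms: acetic anhydride, CC(=O)OC(C)=O
Why: DMAP-catalysed acetylation of the secondary alcohol with retention at C2; the carboxyl group is acetylated in passing to a mixed anhydride, which water cleaves at the less hindered acetyl carbonyl during the aqueous hold.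

Step 11
Reactants: 16 (5R,7R,8S)-7-acetoxy-3,4-[(diphenylmethylene)dioxy]-5-methyl-8-[(2S)-6-methylhept-5-en-2-yl]-5,6,7,8-tetrahydronaphthalene-2-carboxylic acid
Product: 17 (5R,7R,8S)-7-acetoxy-3,4-dihydroxy-5-methyl-8-[(2S)-6-methylhept-5-en-2-yl]-5,6,7,8-tetrahydronaphthalene-2-carboxylic acid (target, CNP0201371.1)
Conditions: AcOH–H2O (4:1), 80 °C
Reagents that add atoms: none
Why: acid-catalysed ketal hydrolysis through the diaryl-stabilized oxocarbenium ion frees the catechol; aqueous acetic acid is expected to be too weak to protonate the trisubstituted alkene or cleave the secondary acetate.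

**Compound list**

1 | (S)-citronellal, (3S)-3,7-dimethyloct-6-enal | O=CC[C@@H](C)CCC=C(C)C | starting material
2 | (E)-1-bromoprop-1-ene | C/C=C/Br | starting material
3 | (E)-prop-1-en-1-yllithium | [Li]/C=C/C | intermediate
4 | (2E,6S)-6,10-dimethylundeca-2,9-dien-4-ol (both carbinol epimers) | C/C=C/C(O)C[C@@H](C)CCC=C(C)C | intermediate
5 | (2E,6S)-6,10-dimethylundeca-2,9-dien-4-one | C/C=C/C(=O)C[C@@H](C)CCC=C(C)C | intermediate
6 | methyl 2,3,4-trihydroxybenzoate | COC(=O)c1ccc(O)c(O)c1O | starting material
7 | methyl 5-chloro-2,3,4-trihydroxybenzoate | COC(=O)c1cc(Cl)c(O)c(O)c1O | intermediate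
8 | methyl 5-chloro-2,3-dihydroxy-4-(trifluoromethanesulfonyloxy)benzoate | COC(=O)c1cc(Cl)c(OS(=O)(=O)C(F)(F)F)c(O)c1O | intermediate
9 | methyl 5-chloro-2,3-[(diphenylmethylene)dioxy]-4-(trifluoromethanesulfonyloxy)benzoate | COC(=O)c1cc(Cl)c(OS(=O)(=O)C(F)(F)F)c2OC(c3ccccc3)(c3ccccc3)Oc12 | intermediate
10 | methyl 5-chloro-2,3-[(diphenylmethylene)dioxy]-4-(4,4,5,5-tetramethyl-1,3,2-dioxaborolan-2-yl)benzoate | COC(=O)c1cc(Cl)c(B3OC(C)(C)C(C)(C)O3)c2OC(c3ccccc3)(c3ccccc3)Oc12 | intermediate
11 | methyl 5-chloro-4-[(2R,6S)-6,10-dimethyl-4-oxoundec-9-en-2-yl]-2,3-[(diphenylmethylene)dioxy]benzoate | COC(=O)c1cc(Cl)c([C@H](C)CC(=O)C[C@@H](C)CCC=C(C)C)c2OC(c3ccccc3)(c3ccccc3)Oc12 | intermediate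
12 | methyl (5R)-3,4-[(diphenylmethylene)dioxy]-5-methyl-8-[(2S)-6-methylhept-5-en-2-yl]-7-oxo-5,6,7,8-tetrahydronaphthalene-2-carboxylate (both C-8 epimers) | O=C1C[C@@H](C)c2c(cc(C(=O)OC)c3OC(c4ccccc4)(c4ccccc4)Oc23)C1[C@@H](C)CCC=C(C)C | intermediate
13 | methyl (5R,7R,8S)-3,4-[(diphenylmethylene)dioxy]-7-hydroxy-5-methyl-8-[(2S)-6-methylhept-5-en-2-yl]-5,6,7,8-tetrahydronaphthalene-2-carboxylate | O[C@@H]1C[C@@H](C)c2c(cc(C(=O)OC)c3OC(c4ccccc4)(c4ccccc4)Oc23)[C@@H]1[C@@H](C)CCC=C(C)C | intermediate
14 | (5R,7R,8S)-3,4-[(diphenylmethylene)dioxy]-7-hydroxy-5-methyl-8-[(2S)-6-methylhept-5-en-2-yl]-5,6,7,8-tetrahydronaphthalene-2-carboxylic acid | O[C@@H]1C[C@@H](C)c2c(cc(C(=O)O)c3OC(c4ccccc4)(c4ccccc4)Oc23)[C@@H]1[C@@H](C)CCC=C(C)C | intermediate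
15 | acetic (5R,7R,8S)-7-acetoxy-3,4-[(diphenylmethylene)dioxy]-5-methyl-8-[(2S)-6-methylhept-5-en-2-yl]-5,6,7,8-tetrahydronaphthalene-2-carboxylic anhydride | CC(=O)O[C@@H]1C[C@@H](C)c2c(cc(C(=O)OC(C)=O)c3OC(c4ccccc4)(c4ccccc4)Oc23)[C@@H]1[C@@H](C)CCC=C(C)C | intermediate
16 | (5R,7R,8S)-7-acetoxy-3,4-[(diphenylmethylene)dioxy]-5-methyl-8-[(2S)-6-methylhept-5-en-2-yl]-5,6,7,8-tetrahydronaphthalene-2-carboxylic acid | CC(=O)O[C@@H]1C[C@@H](C)c2c(cc(C(=O)O)c3OC(c4ccccc4)(c4ccccc4)Oc23)[C@@H]1[C@@H](C)CCC=C(C)C | intermediate
17 | (5R,7R,8S)-7-acetoxy-3,4-dihydroxy-5-methyl-8-[(2S)-6-methylhept-5-en-2-yl]-5,6,7,8-tetrahydronaphthalene-2-carboxylic acid | CC(=O)O[C@@H]1C[C@@H](C)c2c(cc(C(=O)O)c(O)c2O)[C@@H]1[C@@H](C)CCC=C(C)C | target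

**Step count**

Total steps: 11. Longest linear sequence: 9 steps (steps 3–11, from 6 to 17); the enone branch (steps 1–2) joins at step 7.

**Steps most likely to fail, with fallbacks**

1. Step 7 (bears the label). The doubly ortho-substituted boronate may transfer its aryl group to rhodium more slowly than it is protodeboronated, so the 1,4-addition stalls. In the second stage, enolate O-arylation or interference between the two catalysts may divert the ring closure. The fallback uses known reactions as separate steps; it sets out from 1 and 9 and returns to the route at 12. Vinylmagnesium bromide is added to 1 (THF, −78 °C) to give (5S)-5,9-dimethyldeca-1,8-dien-3-ol F1, which Dess–Martin periodinane oxidizes to (5S)-5,9-dimethyldeca-1,8-dien-3-one F2. A Mizoroki–Heck reaction of triflate 9 with F2 (Pd(OAc)2, dppp, Et3N, DMF, 80 °C) gives methyl 5-chloro-4-[(1E,5S)-5,9-dimethyl-3-oxodeca-1,8-dien-1-yl]-2,3-[(diphenylmethylene)dioxy]benzoate F3. Copper-catalysed asymmetric conjugate addition of MeMgBr (CuBr·SMe2, a Josiphos-type ferrocenyl diphosphine, t-BuOMe, −75 °C) then sets C4 and gives 11, here isolated. A separate intramolecular ketone α-arylation (Pd(OAc)2, XPhos, K3PO4, toluene, 100 °C) closes 12. In this sequence the hindered aryl group is attached by a Heck reaction, which tolerates ortho substituents, and the stereocentre is made by adding the small methyl group.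

2. Step 8. The reduction may be a mismatched case: hydride has to arrive on the face that carries the C4 methyl group, so the desired C1 epimer may be reduced slowly and the C1/C2 selectivity may erode; the tetralone may also oxidize in air while it equilibrates. The fallback is substrate-controlled; it sets out from 12 and returns at 13. Reduction with KBH(s-Bu)3 (THF, −78 °C) should attack each C1 epimer anti to its side chain and give 13 together with methyl (5R,7S,8R)-3,4-[(diphenylmethylene)dioxy]-7-hydroxy-5-methyl-8-[(2S)-6-methylhept-5-en-2-yl]-5,6,7,8-tetrahydronaphthalene-2-carboxylate F4. The two 1,2-cis alcohols are separated by chromatography; F4 is oxidized back to 12 with Dess–Martin periodinane, C1 is re-equilibrated with DBU, and the material is recycled.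

3. Step 4. Site selectivity among the three phenols may be lost, or the triflyl group may migrate under base to the neighbouring 3-OH, which would place boron and later ring B on the wrong carbon. The fallback differentiates the 4-oxygen by a temporary ether; it sets out from 7 and returns at 9. Allyl bromide with Li2CO3 in DMF (40 °C) alkylates the most acidic phenol to give methyl 5-chloro-2,3-dihydroxy-4-(prop-2-en-1-yloxy)benzoate F5. Ketalization (Ph2CCl2, K2CO3, MeCN, 80 °C) gives methyl 5-chloro-2,3-[(diphenylmethylene)dioxy]-4-(prop-2-en-1-yloxy)benzoate F6. Deallylation (Pd(PPh3)4, morpholine, THF, rt) gives methyl 5-chloro-2,3-[(diphenylmethylene)dioxy]-4-hydroxybenzoate F7, and triflation of the single free phenol (Tf2O, pyridine, CH2Cl2, 0 °C) gives 9.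

**Further compounds**

F1 | step 7 | (5S)-5,9-dimethyldeca-1,8-dien-3-ol (both carbinol epimers) | C=CC(O)C[C@@H](C)CCC=C(C)C
F2 | step 7 | (5S)-5,9-dimethyldeca-1,8-dien-3-one | C=CC(=O)C[C@@H](C)CCC=C(C)C
F3 | step 7 | methyl 5-chloro-4-[(1E,5S)-5,9-dimethyl-3-oxodeca-1,8-dien-1-yl]-2,3-[(diphenylmethylene)dioxy]benzoate | COC(=O)c1cc(Cl)c(/C=C/C(=O)C[C@@H](C)CCC=C(C)C)c2OC(c3ccccc3)(c3ccccc3)Oc12
F4 | step 8 | methyl (5R,7S,8R)-3,4-[(diphenylmethylene)dioxy]-7-hydroxy-5-methyl-8-[(2S)-6-methylhept-5-en-2-yl]-5,6,7,8-tetrahydronaphthalene-2-carboxylate | O[C@H]1C[C@@H](C)c2c(cc(C(=O)OC)c3OC(c4ccccc4)(c4ccccc4)Oc23)[C@H]1[C@@H](C)CCC=C(C)C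
F5 | step 4 | methyl 5-chloro-2,3-dihydroxy-4-(prop-2-en-1-yloxy)benzoate | C=CCOc1c(Cl)cc(C(=O)OC)c(O)c1O
F6 | step 4 | methyl 5-chloro-2,3-[(diphenylmethylene)dioxy]-4-(prop-2-en-1-yloxy)benzoate | COC(=O)c1cc(Cl)c(OCC=C)c2OC(c3ccccc3)(c3ccccc3)Oc12
F7 | step 4 | methyl 5-chloro-2,3-[(diphenylmethylene)dioxy]-4-hydroxybenzoate | COC(=O)c1cc(Cl)c(O)c2OC(c3ccccc3)(c3ccccc3)Oc12
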